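In the first instants of a run none of the gas is dissolved, so the target cannot start until dissolved gas has built up, and what Monday's run shows of that opening is what I carry to the new flask, which has less protic impurity and runs much longer.

| flask | substrate | gas phase | protic impurity | catalyst | remark | time |
|---|---|---|---|---|---|---|
| Monday's | 0.18 M | 13 mM (held) | 0.054 M | 0.67 mM | run made earlier |  |
| flask | 0.18 M | 13 mM (held) | 0.0360 M | 0.67 mM |  | 20 min |

Monday's run (percent of the substrate charged)

| time / min | target / % |
|---|---|
| 0.333 | 1.1 |
| 1.00 | 4.5 |
| 2.00 | 9.2 |
| 3.00 | 15.5 |
| 4.00 | 19.9 |

(readings scatter by 0.5 percentage points)

- at the start none of the gas is dissolved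
- reactions considered so far: substrate + dissolved gas -> uncatalysed product; substrate + dissolved gas + catalyst -> catalyst + target; gas phase <-> dissolved gas; dissolved gas -> decomposed reagent; dissolved gas + protic impurity -> quenched reagent
- no earlier run changes the charge of protic impurity; that part of a forecast is a guess

* the target standing at 20 min, as a percentage of the substrate charged
* concentration of dissolved gas in solution at 2.0 min, in percent of saturation
* the change that raises the amount of target at 20 min, in percent of the substrate charged most ("none" if none brings more than 2 percentage points) (epsilon / theta / beta / none)
* amount of target at 20 min, in percent of the substrate charged, after theta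

- epsilon: doubling the transfer coefficient of the gas phase, all else as stated
- theta: doubling the amount of catalyst, all else as stated
- beta: doubling the saturation concentration of gas phase, all else as stated

Monday's target climbs from 4.5 % at 1.00 min to 19.9 % at 4.00 min, a nearly straight stretch with a slope of 0.0513 min⁻¹ of the charge. Drawn back, it meets zero at a lag of 0.123 min, but the scatter of one reading is worth 0.0974 min on that line, so the lag is a small and poorly read correction to the time.

In the middle of the run I take the dissolved gas as a quasi-steady state: it enters in proportion to its deficit below saturation and leaves about as fast. Each target consumes one dissolved gas, so I define the gas draw, the fraction of a saturated solution that forming the target consumes per minute, as slope times substrate charged over saturation concentration: 0.711 min⁻¹. My rule is that, while the target forms at this slope, the deficit, as a fraction of saturation, is at least the draw divided by the transfer coefficient, since the other routes also take gas. A short lag reads the sum of filling and emptying, not their ratio, so it gives no level, and no run reads the coefficient; I leave that number open. I commit to the corrected line for the opening, 9.63 % at 2.0 min, assuming the impurity changes little, which is a guess. Towards the end the line cannot hold, since it reaches the whole charge at 19.6 min, so I expect it to bend as the substrate falls.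

The forecast gives 70 % of target, 80 % of saturation at 2.0 min, and doubling the catalyst (theta) as the best change, with 85 %, on the ground that “Gas uptake therefore looks fast”. By my rule, that level asks for a coefficient of at least 3.56 min⁻¹.

The flask gives 74.2 % of target, theta as the best change, and 88.7 % of target after it. Its dissolved gas stands at 33.1 % of saturation at 2.0 min.

    substrate + dissolved gas → uncatalysed product (k = 2.80 M⁻¹ min⁻¹)
    substrate + dissolved gas + catalyst → catalyst + target (k = 21000 M⁻² min⁻¹)
    gas phase ⇌ dissolved gas, rate k3*(csat - [dissolved gas]) (kL = 1.40 min⁻¹)
    dissolved gas → decomposed reagent (k = 0.00730 min⁻¹)
    dissolved gas + protic impurity → quenched reagent (k = 2.50 M⁻¹ min⁻¹)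

The draw of 0.711 min⁻¹ is about half of the transfer coefficient of 1.4 min⁻¹, so while target forms at the opening slope the rule holds dissolved gas at or below 49.2 % of saturation, above the 33.1 % of dissolved gas in the flask at 2.0 min and below the forecast's 80 %. Left until 5.0 min, the neighbouring flask holds 25.1 % of target against 25.0 % on the corrected line, so it is still on the opening slope, and its dissolved gas stands at 38.2 % of saturation, also under that level.

The numbers in the tables are simulated on assumed constants, noise included.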